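No constants came with this flask, so I read the one I wanted from the earlier runs.

common to all: substrate 0.10 M
- Wednesday's: partner 2 equiv; capture agent 2 mM; run made earlier
- Thursday's: partner 1 equiv; capture agent 2 mM; run made earlier
- Saturday's: partner 4 equiv; capture agent 2 mM; run made earlier
- birch: partner 2.00 equiv; capture agent 2.00 mM; one stirred flow tank at steady state, fed with the mixture as stated, mean residence time 25.0 min
- oak: partner 2.00 equiv; capture agent 2.00 mM; a closed flask charged with all of it at once and left for 5.0 min; time 5.0 min
- cedar: partner 2.00 equiv (fed, over 4.00 min); capture agent 2.00 mM; a stirred flask in which partner is dosed at a steady rate over 4.00 min without added volume, worked up at 5.0 min; time 5.0 min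
- ash: partner 2.00 equiv; capture agent 2.00 mM; a single well-mixed tank run continuously and read at steady state, 5.0 min in it on average

| run | time / min | triple product / % | substrate / % |
|---|---|---|---|
| Wednesday's | 0.250 | 4.2 | 40.9 |
| Wednesday's | 0.417 | 10.8 | 23.6 |
| Wednesday's | 0.667 | 17.6 | 9.9 |
| Wednesday's | 1.00 | 24.1 | 2.8 |
| Wednesday's | 2.00 | 30.2 | 0 |
| Wednesday's | 3.00 | 32.5 | 0.3 |
| Thursday's | 0.500 | 2.3 | 41.3 |
| Thursday's | 1.00 | 9.1 | 19.2 |
| Thursday's | 1.50 | 11.0 | 9.7 |
| Thursday's | 2.00 | 13.0 | 6.1 |
| Thursday's | 2.50 | 13.2 | 3.3 |
| Thursday's | 3.00 | 13.1 | 2.3 |
| Saturday's | 0.500 | 34.4 | 3.2 |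
| Saturday's | 1.00 | 32.1 | 0.4 |
| Saturday's | 1.50 | 23.1 | 0 |
| Saturday's | 2.00 | 15.3 | 0 |
| Saturday's | 2.50 | 9.5 | 0.3 |
| Saturday's | 3.00 | 8.9 | 0 |

(scatter of a reading: 1 percentage point)

- the set-up with the highest amount of triple product at the outlet or at the end, in percent of the substrate put in ("none" if the first two lie within 2 percentage points) (birch / oak / cedar / ash / none)
- amount of triple product at the outlet or at the end, in percent of the substrate put in, birch
- amount of triple product at the outlet or at the end, in percent of the substrate put in, oak
- amount of triple product at the outlet or at the end, in percent of the substrate put in, cedar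
- amount of triple product at the outlet or at the end, in percent of the substrate put in, ash

- the stated concentrations are those of everything mixed, before any reaction; amounts are the same in each set-up
- the feed brings no volume worth counting
- the earlier runs were made in a closed, stirred flask

In Saturday's run, hardly any substrate stood at 1.00 min, yet the triple product fell from 32.1 % to 9.5 % by 2.50 min. So I took that fall as a loss to further reaction with partner, pseudo-first-order while partner holds roughly steady:

loss rate = ln(earlier reading / later reading) / time between = 0.812 min⁻¹

I assumed that the chain from substrate to triple product takes 3 partners per substrate, so I put what Saturday's 4 equiv left at about one equivalent, 0.100 M. Dividing gave the wear constant, the loss rate of triple product per unit concentration of partner 0.135 M⁻¹ s⁻¹.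

My objection was Wednesday's run, where the triple product still rose from 30.2 % to 32.5 %. But its 2 equiv is less than the 3 I had assumed for the chain, so I expected little partner late in a closed flask, and I put oak at Wednesday's last reading, 32.5 %.

A tank is fed continuously, so I expected partner to stay present there. For triple product leaving a tank I wrote:

out = made / (one + wear constant × partner × residence time)

Taking Wednesday's 32.5 % as made and guessing 0.100 M of partner, I reckoned 1.53 % for birch and 6.42 % for ash. The guess was the weak point, but a quarter of that partner still gave birch 5.35 %, less than my figure for oak. For cedar I had no such reckoning.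

The forecast named oak as best, with birch 23 %, oak 33 %, cedar 16 % and ash 21 %, reasoning: “The tanks run at depleted steady-state partner, giving lower selectivity”. We agreed in putting oak above the two tanks, but its birch stood well above mine, and so did its ash.

The flasks gave oak as best, with birch 2.69 %, oak 31.3 %, cedar 23.8 % and ash 8.38 %.

    partner + double product → triple product + by-product (k = 0.556 M⁻¹ s⁻¹)
    first product + capture agent → trapped intermediate (k = 0.0419 M⁻¹ s⁻¹)
    partner + triple product → tetra adduct + by-product (k = 0.119 M⁻¹ s⁻¹)
    partner + first product → double product + by-product (k = 0.315 M⁻¹ s⁻¹)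
    substrate + partner → first product + by-product (k = 0.267 M⁻¹ s⁻¹)
    substrate + by-product → side product (k = 0.421 M⁻¹ s⁻¹)

Partner in the birch tank stood at 0.0648 M, and in the ash tank at 0.0751 M. With these in place of my guess, the wear constant of 0.135 M⁻¹ s⁻¹ and the same 32.5 % made gave birch 2.30 % and ash 8.03 %.

The data stem from a simulated flask for substances that don't exist; scatter was added.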